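The 1,2‑dioxane (ring atoms O1, O2, C3 hemiketal, C4, C5, C6) is cut at O1–C6 and C4–C3: a formal (3+3) union of the three‑carbon unit C4–C5–C6, stored as a strained cyclopropane whose C4–C6 σ‑bond is activated by a temporary formyl group on C4, with the unit O1–O2–C3 of a hydroperoxy ortho ester. The key step exploits the 1,3‑relationship of C4 and C6 across C5: the hydroperoxide opens the ring at quaternary C6 with inversion and the released enol closes on the C3 carbenium in the same flask. The precursor is an enantiopure cyclopropanecarbaldehyde from a Charette cyclopropanation; the formyl group is later expelled.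

Key step: step 9

Remark: the facial sense of the Charette cyclopropanation is assigned by analogy with the established outcome for cinnamyl alcohol; should it be opposite, the enantiomeric ligand is used.
Remark: C4 is epimerisable through the ring‑opened β‑keto ester, so it is set last by equilibration and separation, not by a stereospecific step.

Step 1
Reactants: 1 (7‑bromoheptyl)benzene; 2 (S)‑3‑bromo‑2‑methylpropan‑1‑ol
Product: 4 (R)‑2‑methyl‑10‑phenyldecan‑1‑ol, via (7‑phenylheptyl)magnesium bromide 3 (not isolated)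
Conditions: Mg, THF, 40 °C; then 2 (0.4 equiv), Li2CuCl4 (3 mol %), THF, −20 → 0 °C; aq. NH4Cl
Reagents that add atoms: none
Why: Cu‑catalysed sp3–sp3 Grignard cross‑coupling displaces the primary bromide of 2 (one equivalent of 3 is spent on the hydroxyl proton) and does not touch the methyl‑bearing stereocentre, which comes from the chiral pool.

Step 2
Reactants: 4 (R)‑2‑methyl‑10‑phenyldecan‑1‑ol
Product: 5 [(9R)‑10‑iodo‑9‑methyldecyl]benzene
Conditions: I2, PPh3, imidazole, CH2Cl2, 0 °C → rt
Reagents that add atoms: iodine, II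
Why: Appel‑type iodination of a primary alcohol proceeds by SN2 at CH2 and leaves the neighbouring stereocentre unchanged.

Step 3
Reactants: 5 [(9R)‑10‑iodo‑9‑methyldecyl]benzene; 6 prop‑2‑yn‑1‑ol
Product: 8 (5R)‑5‑methyl‑13‑phenyltridec‑2‑yn‑1‑ol, via dilithiated propargyl alcohol 7 (not isolated)
Conditions: 6, n‑BuLi (2.1 equiv), THF/DMPU, −78 → 0 °C; then 5, rt
Reagents that add atoms: none
Why: The acetylide carbon of the propargyl alcohol dianion is alkylated by the primary iodide (SN2), the alkoxide being the poorer nucleophile.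

Step 4
Reactants: 8 (5R)‑5‑methyl‑13‑phenyltridec‑2‑yn‑1‑ol
Product: 10 (2E,5R)‑2,3,5‑trimethyl‑13‑phenyltridec‑2‑en‑1‑ol, via alkenylmagnesium chelate 9 (not isolated)
Conditions: MeMgBr (4 equiv), CuI (20 mol %), THF, reflux; then MeI, 0 °C → rt
Reagents that add atoms: methylmagnesium bromide, C[Mg]Br; iodomethane, CI
Why: CuI‑catalysed anti‑carbomagnesiation of the propargylic alkoxide puts the first methyl on C2 and magnesium on C3 in a five‑membered chelate, and methylation of the alkenyl–Mg bond with retention fixes the (E) tetrasubstituted alkene.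

Step 5
Reactants: 10 (2E,5R)‑2,3,5‑trimethyl‑13‑phenyltridec‑2‑en‑1‑ol
Product: 11 [(1R,2R)‑1,2‑dimethyl‑2‑[(2R)‑2‑methyl‑10‑phenyldecyl]cyclopropyl]methanol
Conditions: Zn(CH2I)2·DME, (4S,5S)‑2‑butyl‑N,N,N′,N′‑tetramethyl‑1,3,2‑dioxaborolane‑4,5‑dicarboxamide (1.2 equiv), CH2Cl2, −10 °C → rt
Reagents that add atoms: bis(iodomethyl)zinc, IC[Zn]CI
Why: Charette asymmetric cyclopropanation (Simmons–Smith type) delivers methylene syn‑stereospecifically to the alkene face chosen by the chiral dioxaborolane bound to the zinc alkoxide, which sets both ring stereocentres, the quaternary carbon that becomes C6 being the one that matters.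

Step 6
Reactants: 11 [(1R,2R)‑1,2‑dimethyl‑2‑[(2R)‑2‑methyl‑10‑phenyldecyl]cyclopropyl]methanol
Product: 12 (1R,2R)‑1,2‑dimethyl‑2‑[(2R)‑2‑methyl‑10‑phenyldecyl]cyclopropane‑1‑carbaldehyde
Conditions: Dess–Martin periodinane, CH2Cl2, 0 °C → rt
Reagents that add atoms: none
Why: Dess–Martin oxidation converts the primary alcohol into the non‑enolisable aldehyde under neutral conditions that leave the cyclopropane intact.

Step 7
Reactants: 13 methyl cyanoacetate
Product: 15 methyl 3,3,3‑trimethoxypropanoate, via imidate hydrochloride 14 (not isolated)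
Conditions: HCl (g), MeOH (1.05 equiv), Et2O, 0 °C; then MeOH (excess), rt
Reagents that add atoms: methanol, CO
Why: Pinner reaction turns the nitrile into the imidate salt, whose alcoholysis gives the ortho ester.

Step 8
Reactants: 15 methyl 3,3,3‑trimethoxypropanoate
Product: 16 methyl 3‑hydroperoxy‑3,3‑dimethoxypropanoate
Conditions: anhydrous H2O2 in Et2O, PPTS (cat.), 4 Å MS, 0 °C; used as a cold solution
Reagents that add atoms: hydrogen peroxide, OO
Why: Acid‑catalysed exchange of one alkoxy group for the more nucleophilic hydroperoxide is the reaction type that converts ketals into α‑alkoxy hydroperoxides, applied here to an ortho ester.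

Step 9
Reactants: 12 (1R,2R)‑1,2‑dimethyl‑2‑[(2R)‑2‑methyl‑10‑phenyldecyl]cyclopropane‑1‑carbaldehyde; 16 methyl 3‑hydroperoxy‑3,3‑dimethoxypropanoate
Product: 18 methyl 2‑[(6S)‑4‑formyl‑3‑methoxy‑4,6‑dimethyl‑6‑[(2R)‑2‑methyl‑10‑phenyldecyl]‑1,2‑dioxan‑3‑yl]acetate (C3/C4 diastereomers), via open‑chain peroxy ortho ester aldehyde 17 (not isolated)
Conditions: TMSOTf (0.2 equiv), 4 Å MS, CH2Cl2, −78 → −20 °C; then aq. NaHCO3
Reagents that add atoms: none
Why: Proposed new method: TMSOTf activates the formyl group of 12, which turns the cyclopropane into a cyclopropylcarbinyl‑type (donor–acceptor) electrophile, and the terminal hydroperoxide oxygen of 16 attacks the quaternary ring carbon from the side opposite to the breaking C4–C6 bond, so that O1–C6 forms with inversion and C6 is set as S while the enol of open‑chain aldehyde 17 is released. Loss of one methoxy group from the tethered peroxy ortho ester then gives an alkoxy‑peroxycarbenium ion at C3, which the enol carbon C4 captures (C4–C3), closing the 1,2‑dioxane in a favoured 6‑(enolexo)‑endo‑trig mode and regenerating the aldehyde. The closest known reaction types are the Lewis‑acid opening of oxetanes by hydroperoxides at the more substituted carbon with inversion, stereoinvertive substitution at quaternary carbons of acyl‑activated cyclopropanes, the (3+3) annulation of nitrones with donor–acceptor cyclopropanes, and the addition of silyl enol ethers to peroxycarbenium ions. C6 is controlled by the configuration of the cyclopropane (stereospecific), whereas the new centres C3 and C4 form without control and are both reset in step 10. The step needs attack at C6 and not at the ring CH2, which the two alkyl donors on C6 should secure by stabilising the developing positive charge, and it needs O‑alkylation to outrun oxidation of the aldehyde, which ring strain and low temperature should favour.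

Step 10
Reactants: 18 methyl 2‑[(6S)‑4‑formyl‑3‑methoxy‑4,6‑dimethyl‑6‑[(2R)‑2‑methyl‑10‑phenyldecyl]‑1,2‑dioxan‑3‑yl]acetate
Product: 20 methyl 2‑[(3S,4R,6S)‑3‑hydroxy‑4,6‑dimethyl‑6‑[(2R)‑2‑methyl‑10‑phenyldecyl]‑1,2‑dioxan‑3‑yl]acetate, via formyl hemiketal 19 (not isolated)
Conditions: TFA, H2O, THF, 0 °C; then K2CO3 (cat.), MeOH, 0 °C → rt; chromatography, C4 epimer resubjected (DBU, MeOH)
Reagents that add atoms: water, O
Why: Aqueous acid hydrolyses the peroxy ketal to hemiketal 19, methoxide then adds to the non‑enolisable formyl group and retro‑Claisen cleavage expels methyl formate, after which C4 is protonated and equilibrates through the ring‑opened β‑keto ester towards the epimer that should be modestly favoured with the 4‑methyl and the long C6 chain both equatorial, while C3 settles with its hydroxyl axial (anomeric effect).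

Compound list
1 | (7‑bromoheptyl)benzene | BrCCCCCCCc1ccccc1 | starting material
2 | (S)‑3‑bromo‑2‑methylpropan‑1‑ol | OC[C@H](C)CBr | starting material
3 | (7‑phenylheptyl)magnesium bromide | Br[Mg]CCCCCCCc1ccccc1 | intermediate
4 | (R)‑2‑methyl‑10‑phenyldecan‑1‑ol | OC[C@H](C)CCCCCCCCc1ccccc1 | intermediate
5 | [(9R)‑10‑iodo‑9‑methyldecyl]benzene | IC[C@H](C)CCCCCCCCc1ccccc1 | intermediate
6 | prop‑2‑yn‑1‑ol | C#CCO | starting material
7 | dilithium salt of prop‑2‑yn‑1‑ol (lithium 3‑lithioprop‑2‑yn‑1‑olate) | [Li+].[Li+].[C-]#CC[O-] | intermediate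
8 | (5R)‑5‑methyl‑13‑phenyltridec‑2‑yn‑1‑ol | OCC#CC[C@H](C)CCCCCCCCc1ccccc1 | intermediate
9 | 4‑methyl‑3‑[(2R)‑2‑methyl‑10‑phenyldecyl]‑2,5‑dihydro‑1,2‑oxamagnesole | CC1=C(C[C@H](C)CCCCCCCCc2ccccc2)[Mg]OC1 | intermediate
10 | (2E,5R)‑2,3,5‑trimethyl‑13‑phenyltridec‑2‑en‑1‑ol | OC/C(C)=C(C)/C[C@H](C)CCCCCCCCc1ccccc1 | intermediate
11 | [(1R,2R)‑1,2‑dimethyl‑2‑[(2R)‑2‑methyl‑10‑phenyldecyl]cyclopropyl]methanol | OC[C@]1(C)C[C@@]1(C)C[C@H](C)CCCCCCCCc2ccccc2 | intermediate
12 | (1R,2R)‑1,2‑dimethyl‑2‑[(2R)‑2‑methyl‑10‑phenyldecyl]cyclopropane‑1‑carbaldehyde | O=C[C@]1(C)C[C@@]1(C)C[C@H](C)CCCCCCCCc2ccccc2 | intermediate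
13 | methyl cyanoacetate | COC(=O)CC#N | starting material
14 | methyl 3‑imino‑3‑methoxypropanoate hydrochloride | COC(=O)CC(=[NH2+])OC.[Cl-] | intermediate
15 | methyl 3,3,3‑trimethoxypropanoate | COC(=O)CC(OC)(OC)OC | intermediate
16 | methyl 3‑hydroperoxy‑3,3‑dimethoxypropanoate | COC(=O)CC(OC)(OC)OO | intermediate
17 | methyl 3,3‑dimethoxy‑3‑{[(4S,6R)‑2,4,6‑trimethyl‑1‑oxo‑14‑phenyltetradecan‑4‑yl]peroxy}propanoate (C2 epimers) | COC(=O)CC(OC)(OC)OO[C@@](C)(C[C@H](C)CCCCCCCCc1ccccc1)CC(C)C=O | intermediate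
18 | methyl 2‑[(6S)‑4‑formyl‑3‑methoxy‑4,6‑dimethyl‑6‑[(2R)‑2‑methyl‑10‑phenyldecyl]‑1,2‑dioxan‑3‑yl]acetate (C3/C4 diastereomers) | COC(=O)CC1(OC)OO[C@@](C)(C[C@H](C)CCCCCCCCc2ccccc2)CC1(C)C=O | intermediate
19 | methyl 2‑[(6S)‑4‑formyl‑3‑hydroxy‑4,6‑dimethyl‑6‑[(2R)‑2‑methyl‑10‑phenyldecyl]‑1,2‑dioxan‑3‑yl]acetate (C3/C4 diastereomers) | COC(=O)CC1(O)OO[C@@](C)(C[C@H](C)CCCCCCCCc2ccccc2)CC1(C)C=O | intermediate
20 | methyl 2‑[(3S,4R,6S)‑3‑hydroxy‑4,6‑dimethyl‑6‑[(2R)‑2‑methyl‑10‑phenyldecyl]‑1,2‑dioxan‑3‑yl]acetate | COC(=O)C[C@]1(O)OO[C@@](C)(C[C@H](C)CCCCCCCCc2ccccc2)C[C@H]1C | target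

Total step count: 10. Longest linear sequence: 8 steps (steps 1–6, 9 and 10); steps 7 and 8 form the short second branch.

Steps most likely to fail

Step 9 (Proposed new method). The hydroperoxide may add to the activated aldehyde and trigger a Baeyer–Villiger‑type loss of the formyl group before it opens the ring. Ionisation at C6 may run ahead of oxygen attack and erode the inversion. Capture of the stabilised C3 carbenium by the enol may also be too slow, so that open‑chain adduct 17 is returned. The fallback uses known reaction types, sets out from 12 and returns at 20. Roskamp homologation of 12 with methyl diazoacetate and SnCl2 should give the cyclopropyl β‑keto ester methyl 3‑[(1R,2R)‑1,2‑dimethyl‑2‑[(2R)‑2‑methyl‑10‑phenyldecyl]cyclopropyl]‑3‑oxopropanoate F1. Homo‑conjugate opening of F1 with HBr in AcOH at the quaternary ring carbon should give the tertiary bromide methyl (8R)‑6‑bromo‑4,6,8‑trimethyl‑3‑oxo‑16‑phenylhexadecanoate F2. Silver‑assisted perhydrolysis of F2 (AgOCOCF3, anhydrous H2O2, Et2O, 0 °C) should give methyl (8R)‑6‑hydroperoxy‑4,6,8‑trimethyl‑3‑oxo‑16‑phenylhexadecanoate F3, which closes spontaneously to the hemiketal 20. Ionisation in the silver step is expected to scramble C6, so this fallback relies on chromatographic separation of the C6 and C4 epimers.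

Step 8. The hydroperoxy ortho ester may lose methanol to a ketene acetal or decompose on concentration, so that the annulation partner never reaches step 9 intact. The fallback sets out from 15 and returns at 18. TMSOTf‑catalysed exchange of 15 with bis(trimethylsilyl) peroxide should give the capped reagent methyl 3,3‑dimethoxy‑3‑[(trimethylsilyl)peroxy]propanoate F4. F4 then takes the place of 16 under the conditions of step 9, the silyl group passing to the departing methoxide.

Step 10. Base may fragment the ring‑opened hydroperoxy β‑keto ester or cleave at the ketone instead of the formyl group, and equilibration at C4 may be incomplete. The fallback avoids base, sets out from 18 and returns at 20. Pinnick oxidation of 18 (NaClO2, NaH2PO4, 2‑methylbut‑2‑ene, t‑BuOH/H2O) should give (6S)‑3‑methoxy‑3‑(2‑methoxy‑2‑oxoethyl)‑4,6‑dimethyl‑6‑[(2R)‑2‑methyl‑10‑phenyldecyl]‑1,2‑dioxane‑4‑carboxylic acid F5. Aqueous TFA in THF should hydrolyse the ketal to the hemiketal acid (6S)‑3‑hydroxy‑3‑(2‑methoxy‑2‑oxoethyl)‑4,6‑dimethyl‑6‑[(2R)‑2‑methyl‑10‑phenyldecyl]‑1,2‑dioxane‑4‑carboxylic acid F6. As a β‑keto acid in its open form, F6 should decarboxylate on gentle warming to 20, with C4 again set by protonation and equilibration.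

Further compounds
F1 | step 9 | methyl 3‑[(1R,2R)‑1,2‑dimethyl‑2‑[(2R)‑2‑methyl‑10‑phenyldecyl]cyclopropyl]‑3‑oxopropanoate | COC(=O)CC(=O)[C@]1(C)C[C@@]1(C)C[C@H](C)CCCCCCCCc2ccccc2
F2 | step 9 | methyl (8R)‑6‑bromo‑4,6,8‑trimethyl‑3‑oxo‑16‑phenylhexadecanoate (C4/C6 mixture) | COC(=O)CC(=O)C(C)CC(C)(Br)C[C@H](C)CCCCCCCCc1ccccc1
F3 | step 9 | methyl (8R)‑6‑hydroperoxy‑4,6,8‑trimethyl‑3‑oxo‑16‑phenylhexadecanoate (C4/C6 mixture) | COC(=O)CC(=O)C(C)CC(C)(OO)C[C@H](C)CCCCCCCCc1ccccc1
F4 | step 8 | methyl 3,3‑dimethoxy‑3‑[(trimethylsilyl)peroxy]propanoate | COC(=O)CC(OC)(OC)OO[Si](C)(C)C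
F5 | step 10 | (6S)‑3‑methoxy‑3‑(2‑methoxy‑2‑oxoethyl)‑4,6‑dimethyl‑6‑[(2R)‑2‑methyl‑10‑phenyldecyl]‑1,2‑dioxane‑4‑carboxylic acid | COC(=O)CC1(OC)OO[C@@](C)(C[C@H](C)CCCCCCCCc2ccccc2)CC1(C)C(=O)O
F6 | step 10 | (6S)‑3‑hydroxy‑3‑(2‑methoxy‑2‑oxoethyl)‑4,6‑dimethyl‑6‑[(2R)‑2‑methyl‑10‑phenyldecyl]‑1,2‑dioxane‑4‑carboxylic acid | COC(=O)CC1(O)OO[C@@](C)(C[C@H](C)CCCCCCCCc2ccccc2)CC1(C)C(=O)O
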